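In a one-step world, substrate + coupling partner → product, and a flask that stops with substrate left has met either equilibrium or the end of its partner.

| flask | substrate | coupling partner | free catalyst | remark | time |
|---|---|---|---|---|---|
| blue | 0.15 M | 1.2 equiv | 0.5 mol% | the very flask that is asked about, followed so far |  |
| red | 0.15 M | 1.2 equiv | 0.34 mol% | run made earlier |  |
| flask | 0.15 M | 1.20 equiv | 0.5 mol% |  | 2.0 d |

- blue (time / h: product / %, substrate / %): 2.00: 35.7, 64.1; 6.00: 45.6, 53.8; 10.0: 45.9, 52.9; 15.0: 46.0, 53.5; 20.0: 46.5, 52.1; 30.0: 45.2, 53.9
- red (time / h: product / %, substrate / %): 0.167: 5.1, 97.7; 0.500: 8.9, 89.8; 0.833: 13.9, 84.8; 1.33: 21.8, 77.9; 2.00: 27.1, 73.5; 2.50: 30.9, 69.2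

(each reading ± 1 percentage point)

- midnight: change nothing and wait 50 h more
- dusk: at 2.0 d add substrate, 50.0 % of the amount charged, then wait 50 h
- dawn: at 2.0 d add free catalyst, 100 % of the amount charged, then wait 50 h
- noon: at 2.0 d add coupling partner, 100 % of the amount charged, then wait 50 h

- additions leave the volume as it is
- a reading or a percentage of product counts all its forms, free or not

- product, in percent of the substrate first charged, at 2.0 d
- the remedy with the largest gain of product, or "none" below 2 percentage points (midnight / dusk / dawn / noon / none)
- product present, in percent of the substrate first charged, after dusk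
- product present, in percent of the substrate first charged, after dawn

1. The blue run is the asked flask. From 6.00 h to 30.0 h it holds a plateau of 45.8 %, so "now" is read as that, with substrate near 53.9 %.

2. Dividing the plateau by the 1.2 equiv charged gives 38.2 %: the partner share, product formed per partner charged.

3. Dusk is bracketed from below by the plateau, the case of a flask at the end of its partner, where new substrate adds no product. From above stands the equilibrium case, the forecast's 60.8 %. The readings have no partner column, and the red run, at 30.9 % after 2.50 h, is still climbing, so this reckoning leaves the bracket open.

4. Noon's lower end is taken from the equilibrium case, the forecast's 64. From above, a second charge reckoned at the same share brings the flask to 91.7 %. Noon's lower end, 64, stands against dusk's upper end, 60.8 %, so this reckoning commits to noon.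

5. The forecast gives 46 %, noon, 60.8 % after dusk and 46 % after dawn, on the ground “So this is equilibrium”. That places dusk at the top of the bracket.

6. The flask gives 45.9 %, noon as best, 45.9 % after dusk and 45.9 % after dawn.

    free catalyst + product ⇌ idle complex, settled at all times (K = 16.0 L mol⁻¹)
    catalyst intermediate B → free catalyst + product (k = 21000 h⁻¹)
    substrate + free catalyst → catalyst intermediate A (k = 650 L mol⁻¹ h⁻¹)
    coupling partner + catalyst intermediate A ⇌ catalyst intermediate B (K = 12.0 L mol⁻¹, k = 1300 L mol⁻¹ h⁻¹)
    coupling partner → decomposed reagent (k = 0.560 h⁻¹)
    2 catalyst intermediate B ⇌ resting dimer (K = 13000 L mol⁻¹, k = 13000 L mol⁻¹ h⁻¹)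

At 48.0 h the flask holds 0 % of its coupling partner, the limiting reagent despite its excess. Of that charge, 38.2 % became product and 61.8 % became decomposed reagent. Dusk gains 0 percentage points, the lower end of its bracket. The share of 38.2 % promised noon a gain of 45.8 %, and noon gains 28 points. The neighbouring flask, charged with 0.300 equiv, reckons to 11.5 % at that share. It gives 16.8 %, a share of 56.0 %, with 0 % of its partner left and substrate at 82.7 %.

The runs were generated by integration for an exercise; noise was put on by code.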